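## Retrosynthetic overview

1. Target 14 ⇐ late allylic (Riley) oxidation of the isopropenyl CH3 of the fully acylated toxol derivative 12.
2. 12 ⇐ tigloylation of the (R)-carbinol obtained by asymmetric transfer hydrogenation of the 5-acetyl group of toxol acetate 9.
3. Toxol 8 ⇐ key step: one-flask chiral sulfur-ylide annulation of 5-acetylsalicylaldehyde 2. The dihydrofuran ring closes by intramolecular phenoxide C–O bond formation (O1–C2) on a trans-vinyl epoxide, which sets C2 and C3.
4. 2 ⇐ ortho-formylation of 4'-hydroxyacetophenone 1; sulfonium salt 5 ⇐ isothiocineole 3 + methallyl bromide 4.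
5. Ring order: the benzene ring is bought; the dihydrofuran ring is the only ring formed (step 3).

Assumption: the sense of induction of salt 5 in step 3 (→ 2R,3R epoxide) is predicted from the usual ylide model (vinyl group syn to the sulfur lone pair, aldehyde approaching anti to the CMe2 group); if it proves opposite, the (S)-limonene-derived antipode of 3 is used with nothing else changed.

## Route

Step 1
Reactants: 1 4'-hydroxyacetophenone
Product: 2 5-acetyl-2-hydroxybenzaldehyde
Conditions: MgCl2, Et3N, (CH2O)n, MeCN, reflux; aq. HCl work-up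
Reagents that add atoms: paraformaldehyde (as formaldehyde), C=O
Why: Magnesium-mediated ortho-formylation (Casnati–Skattebøl) directs formaldehyde to the free ortho position (para is blocked by the acetyl group) and a second formaldehyde oxidises the salicyl alkoxide to the aldehyde by Oppenauer-type hydride transfer; no stereocentre is formed.

Step 2
Reactants: 3 isothiocineole ((R)-limonene-derived enantiomer); 4 methallyl bromide (3-bromo-2-methylprop-1-ene)
Product: 5 S-(2-methylallyl)isothiocineolium tetrafluoroborate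
Conditions: NaBF4 (aq.), CH2Cl2, rt, 48 h
Reagents that add atoms: sodium tetrafluoroborate, [Na+].F[B-](F)(F)F
Why: SN2 S-alkylation of the thioether by the allylic bromide with Br/BF4 counter-ion exchange gives the salt, and alkylation on the exposed exo lone pair of sulfur gives a single sulfonium diastereomer.

Step 3
Reactants: 2 5-acetyl-2-hydroxybenzaldehyde; 5 S-(2-methylallyl)isothiocineolium tetrafluoroborate
Product: 8 toxol [(2S,3R)-5-acetyl-3-hydroxy-2-isopropenyl-2,3-dihydrobenzofuran], via sulfonium ylide 6 (not isolated), via vinyl epoxide 7 (not isolated)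
Conditions: KOH (2.5 equiv), MeCN/H2O 9:1, 0 °C → rt, then 40 °C; aq. NH4Cl
Reagents that add atoms: none
Why: Proposed new method: an enantioselective one-flask formal [4+1] annulation of an unprotected salicylaldehyde with a chiral sulfonium methallylide, in which KOH forms the phenoxide of 2 and ylide 6, the ylide adds to the aldehyde through its open face and the anti-betaine closes to the trans-(2R,3R)-vinyl epoxide 7 (sets C3 as R), and the ortho-phenoxide then opens the epoxide at the allylic carbon by anti (SN2, 5-endo) C–O bond formation with inversion (sets C2 as S, hence the 2,3-trans ring); the closest known reaction types are chiral sulfur-ylide (Corey–Chaykovsky) epoxidation of aryl aldehydes, formation of 2,3-dihydrobenzofuran-3-ols from salicylaldehydes with achiral sulfur ylides, and base-induced cyclisation of 2-(oxiranyl)phenols.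

Step 4
Reactants: 8 toxol
Product: 9 toxol acetate [(2S,3R)-5-acetyl-2-isopropenyl-2,3-dihydrobenzofuran-3-yl acetate]
Conditions: Ac2O, pyridine, DMAP (cat.), CH2Cl2, 0 °C → rt
Reagents that add atoms: acetic anhydride, CC(=O)OC(C)=O
Why: DMAP-catalysed O-acylation of the secondary benzylic alcohol occurs at oxygen only, so C3 keeps its R configuration.

Step 5
Reactants: 9 toxol acetate
Product: 10 (2S,3R)-5-[(1R)-1-hydroxyethyl]-2-isopropenyl-2,3-dihydrobenzofuran-3-yl acetate
Conditions: RuCl[(R,R)-TsDPEN](p-cymene) (1 mol%), HCO2H/Et3N 5:2, 30 °C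
Reagents that add atoms: none
Why: Noyori asymmetric transfer hydrogenation reduces only the aryl methyl ketone (isopropenyl alkene and acetate untouched), and the (R,R)-catalyst gives the (R)-1-arylethanol through the CH/π-organised outer-sphere transition state, as for acetophenone.

Step 6
Reactants: 10 (2S,3R)-5-[(1R)-1-hydroxyethyl]-2-isopropenyl-2,3-dihydrobenzofuran-3-yl acetate; 11 tiglic acid
Product: 12 (1R)-1-[(2S,3R)-3-acetoxy-2-isopropenyl-2,3-dihydrobenzofuran-5-yl]ethyl (E)-2-methylbut-2-enoate
Conditions: DCC, DMAP (cat.), CH2Cl2, 0 °C → rt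
Reagents that add atoms: none
Why: Steglich esterification acylates the carbinol oxygen without breaking its C–O bond, so the R centre is retained, and the E (tiglate) geometry is the stable one.

Step 7
Reactants: 12 (1R)-1-[(2S,3R)-3-acetoxy-2-isopropenyl-2,3-dihydrobenzofuran-5-yl]ethyl (E)-2-methylbut-2-enoate
Product: 14 target CNP0294391.1, via allylic alcohol 13 (not isolated)
Conditions: SeO2 (1.5 equiv), 1,4-dioxane (trace H2O), 70 °C
Reagents that add atoms: selenium dioxide, O=[Se]=O
Why: Riley allylic oxidation (ene reaction then [2,3]-sigmatropic shift) converts the methyl of the electron-rich 1,1-disubstituted alkene into CH2OH (13) and on to the conjugated aldehyde, while the electron-poor tiglate alkene and all three stereocentres are not touched.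

## Compound list

1 | 4'-hydroxyacetophenone | CC(=O)c1ccc(O)cc1 | starting material
2 | 5-acetyl-2-hydroxybenzaldehyde | CC(=O)c1ccc(O)c(C=O)c1 | intermediate
3 | isothiocineole, (R)-limonene-derived enantiomer: (1R,4S,5R)-4,7,7-trimethyl-6-thiabicyclo[3.2.1]octane (2,8-epithio-cis-p-menthane, C4 methyl cis to sulfur) | C[C@H]1CC[C@@H]2C[C@H]1SC2(C)C | starting material
4 | methallyl bromide (3-bromo-2-methylprop-1-ene) | CC(=C)CBr | starting material
5 | S-(2-methylallyl)isothiocineolium tetrafluoroborate (allyl group on the exo lone pair of sulfur) | C[C@H]1CC[C@@H]2C[C@H]1[S@@+](CC(C)=C)C2(C)C.F[B-](F)(F)F | intermediate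
6 | sulfonium ylide of 5 (carbanion on the allylic carbon next to sulfur; formed in the flask, not isolated) | C[C@H]1CC[C@@H]2C[C@H]1[S@@+]([CH-]C(C)=C)C2(C)C | intermediate
7 | 1-{4-hydroxy-3-[(2R,3R)-3-(prop-1-en-2-yl)oxiran-2-yl]phenyl}ethan-1-one (trans-vinyl epoxide, present as its potassium phenoxide; not isolated) | CC(=O)c1ccc(O)c(c1)[C@H]1O[C@@H]1C(C)=C | intermediate
8 | toxol, 1-[(2S,3R)-3-hydroxy-2-(prop-1-en-2-yl)-2,3-dihydro-1-benzofuran-5-yl]ethan-1-one (2,3-trans) | C=C(C)[C@@H]1Oc2ccc(C(C)=O)cc2[C@H]1O | intermediate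
9 | toxol acetate, (2S,3R)-5-acetyl-2-(prop-1-en-2-yl)-2,3-dihydro-1-benzofuran-3-yl acetate | C=C(C)[C@@H]1Oc2ccc(C(C)=O)cc2[C@H]1OC(C)=O | intermediate
10 | (2S,3R)-5-[(1R)-1-hydroxyethyl]-2-(prop-1-en-2-yl)-2,3-dihydro-1-benzofuran-3-yl acetate | C=C(C)[C@@H]1Oc2ccc([C@@H](C)O)cc2[C@H]1OC(C)=O | intermediate
11 | tiglic acid, (E)-2-methylbut-2-enoic acid | C/C=C(\C)C(=O)O | starting material
12 | (1R)-1-[(2S,3R)-3-acetoxy-2-(prop-1-en-2-yl)-2,3-dihydro-1-benzofuran-5-yl]ethyl (2E)-2-methylbut-2-enoate | C=C(C)[C@@H]1Oc2ccc([C@@H](C)OC(=O)/C(C)=C/C)cc2[C@H]1OC(C)=O | intermediate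
13 | (1R)-1-[(2S,3R)-3-acetoxy-2-(3-hydroxyprop-1-en-2-yl)-2,3-dihydro-1-benzofuran-5-yl]ethyl (2E)-2-methylbut-2-enoate (not isolated) | C=C(CO)[C@@H]1Oc2ccc([C@@H](C)OC(=O)/C(C)=C/C)cc2[C@H]1OC(C)=O | intermediate
14 | CNP0294391.1, (1R)-1-[(2S,3R)-3-acetoxy-2-(3-oxoprop-1-en-2-yl)-2,3-dihydro-1-benzofuran-5-yl]ethyl (2E)-2-methylbut-2-enoate | C=C(C=O)[C@@H]1Oc2ccc([C@@H](C)OC(=O)/C(C)=C/C)cc2[C@H]1OC(C)=O | target

## Step count and risks

Total steps: 7 (steps 1–7). Longest linear sequence: 6 (steps 1, 3, 4, 5, 6, 7); step 2 is a one-step side branch for the ylide precursor.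

Most likely to fail, in order:

Step 3 (the proposed new annulation). Risks: the phenoxide-deactivated aldehyde may add the ylide slowly; the phenoxide may be O-allylated by salt 5; trans/cis or enantioselectivity may be insufficient; the benzylic C–O bond of 7 may ionise and scramble C3. The fallback uses known chemistry and takes its asymmetry from catalyst-controlled alkene epoxidation instead of the ylide. It sets out from 2 and returns at 8. The phenol is silylated (TIPSCl, imidazole) to give 5-acetyl-2-(triisopropylsilyloxy)benzaldehyde F1. Wittig olefination of the aldehyde with (2-methylallyl)triphenylphosphorane, followed by iodine-catalysed E/Z equilibration, gives the (E)-aryl diene F2. Shi epoxidation (D-fructose-derived ketone, Oxone, pH 10.5) of the styrenyl double bond gives the (2R,3R)-vinyl epoxide silyl ether F3, with the same facial sense as for trans-stilbene and trans-β-methylstyrene. TBAF then releases the phenoxide, which cyclises onto the allylic epoxide carbon to give 8.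

Step 7 (SeO2 oxidation). Risks: stopping at alcohol 13, attack on the tiglate γ-methyl, or acid-promoted loss of the benzylic esters. The fallback sets out from 12 and returns at 14. A Schenck ene reaction with singlet oxygen (O2, hν, tetraphenylporphyrin, CH2Cl2, 0 °C) on the isopropenyl group gives the primary allylic hydroperoxide F4. This is dehydrated with Ac2O/pyridine/DMAP (Kornblum–DeLaMare) to the enal 14.

Step 1 (ortho-formylation). Risks: the acetyl group slows the reaction, and the methyl ketone may be hydroxymethylated by formaldehyde. The fallback sets out from 1 and returns at 2. Blanc chloromethylation (paraformaldehyde, conc. HCl) gives 1-[3-(chloromethyl)-4-hydroxyphenyl]ethan-1-one F5. Hydrolysis (aq. NaHCO3, acetone) gives 1-[4-hydroxy-3-(hydroxymethyl)phenyl]ethan-1-one F6. Selective MnO2 oxidation of the benzylic alcohol then gives 2.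

## Further compounds

F1 | step 3 | 5-acetyl-2-[(triisopropylsilyl)oxy]benzaldehyde | CC(=O)c1ccc(O[Si](C(C)C)(C(C)C)C(C)C)c(C=O)c1
F2 | step 3 | 1-{3-[(1E)-3-methylbuta-1,3-dien-1-yl]-4-[(triisopropylsilyl)oxy]phenyl}ethan-1-one | CC(=O)c1ccc(O[Si](C(C)C)(C(C)C)C(C)C)c(/C=C/C(C)=C)c1
F3 | step 3 | 1-{3-[(2R,3R)-3-(prop-1-en-2-yl)oxiran-2-yl]-4-[(triisopropylsilyl)oxy]phenyl}ethan-1-one | CC(=O)c1ccc(O[Si](C(C)C)(C(C)C)C(C)C)c(c1)[C@H]1O[C@@H]1C(C)=C
F4 | step 7 | (1R)-1-[(2S,3R)-3-acetoxy-2-(3-hydroperoxyprop-1-en-2-yl)-2,3-dihydro-1-benzofuran-5-yl]ethyl (2E)-2-methylbut-2-enoate | C=C(COO)[C@@H]1Oc2ccc([C@@H](C)OC(=O)/C(C)=C/C)cc2[C@H]1OC(C)=O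
F5 | step 1 | 1-[3-(chloromethyl)-4-hydroxyphenyl]ethan-1-one | CC(=O)c1ccc(O)c(CCl)c1
F6 | step 1 | 1-[4-hydroxy-3-(hydroxymethyl)phenyl]ethan-1-one | CC(=O)c1ccc(O)c(CO)c1
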